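**Plan**

- Target: (2S)-7,4'-dihydroxy-6,8-diprenylflavanone (prenyl = 3-methylbut-2-enyl). The last cuts are the two O–Si bonds and the C2–H/C3–H pair, which lead back to a flavone.
- Ring C is cut at C4a–C4, C4–C3 and O1–C2. The C4 carbonyl lies between C4a of ring A and the C3–C2–aryl unit, and O1 sits on C8a next to C4a, so ring C is an ortho-iodophenol plus CO plus an arylacetylene.
- The iodophenol is cut at its two aryl–CH2 bonds and its C–I bond, back to resorcinol. Three successive MOM-directed ortho-lithiations install prenyl, prenyl and iodine; direct C-prenylation of a free iodoresorcinol is avoided as unselective.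
- Forward: rings A and B are bought (resorcinol, 4-hydroxybenzaldehyde). Ring C is the only ring formed, by 6-endo closure in the carbonylative annulation.
- Stereochemistry: the single stereocentre C2 (S) is set after ring formation by ligand-controlled asymmetric copper hydride 1,4-reduction of C2=C3. Buffered fluoride desilylation preserves it.

Key step: step 8

Assumption: (S)-DTBM-SEGPHOS is taken to deliver hydride to the face of C2 that gives 2S; the sense is to be confirmed on the first run, and the (R)-ligand is used if it proves opposite.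

**Step 1**
Reactants: 1 resorcinol
Product: 2 1,3-bis(methoxymethoxy)benzene
Conditions: MOMCl, i-Pr2NEt, CH2Cl2, 0 °C → rt
Reagents that add atoms: chloromethyl methyl ether, COCCl
Why: Standard O-alkylation of both phenols with MOMCl under Hünig's base (MOM protection) installs two ortho-directing acetal groups that survive organolithium bases.

**Step 2**
Reactants: 2 1,3-bis(methoxymethoxy)benzene; 3 prenyl bromide
Product: 5 1,3-bis(methoxymethoxy)-2-(3-methylbut-2-enyl)benzene, via C2-aryllithium 4 (not isolated)
Conditions: n-BuLi, THF, 0 °C → rt; then 3, −78 °C → rt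
Reagents that add atoms: none
Why: Directed ortho-metalation removes the C2–H flanked by both OMOM groups, and the aryllithium undergoes SN2 allylation with the primary allylic bromide to give the linear prenyl group.

**Step 3**
Reactants: 5 1,3-bis(methoxymethoxy)-2-(3-methylbut-2-enyl)benzene; 3 prenyl bromide
Product: 7 1,3-bis(methoxymethoxy)-2,4-bis(3-methylbut-2-enyl)benzene, via C4-aryllithium 6 (not isolated)
Conditions: n-BuLi, TMEDA, THF, 0 °C; then 3, −78 °C → rt
Reagents that add atoms: none
Why: A second directed ortho-metalation followed by allylation; the two remaining positions ortho to an OMOM group (C4 and C6) are equivalent by symmetry, so only one regioisomer can form.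

**Step 4**
Reactants: 7 1,3-bis(methoxymethoxy)-2,4-bis(3-methylbut-2-enyl)benzene
Product: 9 1-iodo-2,4-bis(methoxymethoxy)-3,5-bis(3-methylbut-2-enyl)benzene, via C6-aryllithium 8 (not isolated)
Conditions: n-BuLi, TMEDA, THF, 0 °C; then ICH2CH2I, −78 °C → rt
Reagents that add atoms: 1,2-diiodoethane, ICCI
Why: A third directed ortho-metalation at the only C–H still ortho to an OMOM group, then iodination of the aryllithium with 1,2-diiodoethane, which transfers iodine without free I2 so the prenyl alkenes are left alone.

**Step 5**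
Reactants: 9 1-iodo-2,4-bis(methoxymethoxy)-3,5-bis(3-methylbut-2-enyl)benzene
Product: 10 4-iodo-2,6-bis(3-methylbut-2-enyl)benzene-1,3-diol
Conditions: conc. HCl (cat.), MeOH, rt → 40 °C
Reagents that add atoms: none
Why: Acid-catalysed methanolysis of aryl MOM acetals, the usual unmasking of prenylated phenols; the mild temperature should limit addition of the phenols to the prenyl double bonds, and the aryl iodide is inert.

**Step 6**
Reactants: 11 4-hydroxybenzaldehyde
Product: 12 4-(triisopropylsilyloxy)benzaldehyde
Conditions: TIPSCl, imidazole, DMF, rt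
Reagents that add atoms: triisopropylsilyl chloride, CC(C)[Si](Cl)(C(C)C)C(C)C
Why: Imidazole-promoted silylation of a phenol; the bulky TIPS ether is chosen because it must later withstand a hot secondary amine.

**Step 7**
Reactants: 12 4-(triisopropylsilyloxy)benzaldehyde
Product: 13 (4-ethynylphenoxy)triisopropylsilane
Conditions: TMSCHN2, LDA, THF, −78 °C; then 12, −78 °C → rt
Reagents that add atoms: trimethylsilyldiazomethane, C[Si](C)(C)C=[N+]=[N-]
Why: Colvin homologation, in which lithiated trimethylsilyldiazomethane adds to the aldehyde and loss of silanolate and N2 with a 1,2-hydrogen shift gives the terminal alkyne; the aprotic low-temperature conditions avoid the carbonate/methanol medium that could cleave the aryl silyl ether.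

**Step 8**
Reactants: 10 4-iodo-2,6-bis(3-methylbut-2-enyl)benzene-1,3-diol; 13 (4-ethynylphenoxy)triisopropylsilane; 14 carbon monoxide
Product: 17 7-hydroxy-6,8-bis(3-methylbut-2-enyl)-2-[4-(triisopropylsilyloxy)phenyl]-4H-chromen-4-one, via ynone 15 (not isolated), via enaminone 16 (not isolated)
Conditions: PdCl2(dppf) (5 mol %), Et2NH (solvent), CO (20 atm), 100 °C
Reagents that add atoms: none
Why: Oxidative addition of Pd(0) into the C–I bond of 10 and CO insertion give an aroylpalladium iodide, which couples with alkyne 13 (deprotonated by the amine at palladium, no copper) to ynone 15, forming C4a–C4 and C4–C3; diethylamine then adds to 15 to give enaminone 16, and the ortho phenol displaces the amine by addition–elimination, forming O1–C2. The closest known reaction type is the palladium-catalysed carbonylative Sonogashira coupling–cyclisation of ortho-iodophenols with terminal alkynes in a secondary amine, an established flavone synthesis. Ring C closes in the 6-endo mode (formally 6-endo-dig on the ynone, realised as 6-endo-trig addition–elimination on the enaminone). No stereocentre is formed. Three selectivities are needed: CO insertion before alkyne coupling (otherwise a 2-arylbenzofuran results), favoured by CO pressure, the electron-rich aryl group and the absence of copper; 6-endo over 5-exo closure (aurone), secured by the enaminone pathway; and closure by the correct oxygen, secured by geometry, since only the hydroxyl ortho to the acyl group can reach C2 while the other, para to the carbonyl and flanked by two prenyl groups, is a spectator. The iodine has only C5–H as carbon neighbour, both prenyl groups are meta to it so no Heck pathway is open, and the aryl TIPS ether and trisubstituted alkenes are inert to Pd(0), CO and amine.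

**Step 9**
Reactants: 17 7-hydroxy-6,8-bis(3-methylbut-2-enyl)-2-[4-(triisopropylsilyloxy)phenyl]-4H-chromen-4-one
Product: 18 7-(tert-butyldimethylsilyloxy)-6,8-bis(3-methylbut-2-enyl)-2-[4-(triisopropylsilyloxy)phenyl]-4H-chromen-4-one
Conditions: TBSCl, imidazole, DMF, rt
Reagents that add atoms: tert-butyldimethylsilyl chloride, CC(C)(C)[Si](C)(C)Cl
Why: Silylation of the acidic 7-hydroxyl (a vinylogous acid) with the smaller TBS group, which fits between the two prenyl groups and masks the only protic site before the hydride step.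

**Step 10**
Reactants: 18 7-(tert-butyldimethylsilyloxy)-6,8-bis(3-methylbut-2-enyl)-2-[4-(triisopropylsilyloxy)phenyl]-4H-chromen-4-one
Product: 20 (2S)-7-(tert-butyldimethylsilyloxy)-6,8-bis(3-methylbut-2-enyl)-2-[4-(triisopropylsilyloxy)phenyl]-2,3-dihydro-4H-chromen-4-one, via silyl enol ether 19 (not isolated)
Conditions: Cu(OAc)2·H2O (5 mol %), (S)-DTBM-SEGPHOS (5 mol %), (EtO)2MeSiH, toluene, 0 °C → rt; then AcOH, THF/H2O, 0 °C
Reagents that add atoms: none
Why: Asymmetric copper hydride conjugate reduction (1,4-hydrosilylation) of a chromone, in which the chiral bisphosphine–CuH adds hydride to one face of C2 and so sets the 2S centre by ligand control; the enolate is held as silyl enol ether 19, which blocks 1,2-reduction and ring opening until mild acid releases the ketone, and the isolated prenyl alkenes and aryl silyl ethers do not react.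

**Step 11**
Reactants: 20 (2S)-7-(tert-butyldimethylsilyloxy)-6,8-bis(3-methylbut-2-enyl)-2-[4-(triisopropylsilyloxy)phenyl]-2,3-dihydro-4H-chromen-4-one
Product: 21 (2S)-7-hydroxy-2-(4-hydroxyphenyl)-6,8-bis(3-methylbut-2-enyl)-2,3-dihydro-4H-chromen-4-one
Conditions: TBAF, AcOH, THF, 0 °C
Reagents that add atoms: none
Why: Fluoride cleavage of both aryl silyl ethers; the acetic acid buffer keeps the medium from becoming basic, so the flavanone should not open to the chalcone phenoxide and C2 should keep its configuration, while the prenyl groups are untouched.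

**Compound list**

1 | resorcinol (benzene-1,3-diol) | Oc1cccc(O)c1 | starting material
2 | 1,3-bis(methoxymethoxy)benzene | COCOc1cccc(OCOC)c1 | intermediate
3 | prenyl bromide (1-bromo-3-methylbut-2-ene) | CC(C)=CCBr | starting material
4 | [2,6-bis(methoxymethoxy)phenyl]lithium | [Li]c1c(OCOC)cccc1OCOC | intermediate
5 | 1,3-bis(methoxymethoxy)-2-(3-methylbut-2-enyl)benzene | COCOc1cccc(OCOC)c1CC=C(C)C | intermediate
6 | [2,4-bis(methoxymethoxy)-3-(3-methylbut-2-enyl)phenyl]lithium | [Li]c1ccc(OCOC)c(CC=C(C)C)c1OCOC | intermediate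
7 | 1,3-bis(methoxymethoxy)-2,4-bis(3-methylbut-2-enyl)benzene | COCOc1ccc(CC=C(C)C)c(OCOC)c1CC=C(C)C | intermediate
8 | [2,4-bis(methoxymethoxy)-3,5-bis(3-methylbut-2-enyl)phenyl]lithium | [Li]c1cc(CC=C(C)C)c(OCOC)c(CC=C(C)C)c1OCOC | intermediate
9 | 1-iodo-2,4-bis(methoxymethoxy)-3,5-bis(3-methylbut-2-enyl)benzene | COCOc1c(I)cc(CC=C(C)C)c(OCOC)c1CC=C(C)C | intermediate
10 | 4-iodo-2,6-bis(3-methylbut-2-enyl)benzene-1,3-diol | CC(C)=CCc1cc(I)c(O)c(CC=C(C)C)c1O | intermediate
11 | 4-hydroxybenzaldehyde | O=Cc1ccc(O)cc1 | starting material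
12 | 4-(triisopropylsilyloxy)benzaldehyde | O=Cc1ccc(O[Si](C(C)C)(C(C)C)C(C)C)cc1 | intermediate
13 | (4-ethynylphenoxy)triisopropylsilane | C#Cc1ccc(O[Si](C(C)C)(C(C)C)C(C)C)cc1 | intermediate
14 | carbon monoxide | [C-]#[O+] | starting material
15 | 1-[2,4-dihydroxy-3,5-bis(3-methylbut-2-enyl)phenyl]-3-[4-(triisopropylsilyloxy)phenyl]prop-2-yn-1-one (ynone) | CC(C)=CCc1cc(C(=O)C#Cc2ccc(O[Si](C(C)C)(C(C)C)C(C)C)cc2)c(O)c(CC=C(C)C)c1O | intermediate
16 | 3-(diethylamino)-1-[2,4-dihydroxy-3,5-bis(3-methylbut-2-enyl)phenyl]-3-[4-(triisopropylsilyloxy)phenyl]prop-2-en-1-one (enaminone, alkene geometry not defined) | CCN(CC)C(=CC(=O)c1cc(CC=C(C)C)c(O)c(CC=C(C)C)c1O)c1ccc(O[Si](C(C)C)(C(C)C)C(C)C)cc1 | intermediate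
17 | 7-hydroxy-6,8-bis(3-methylbut-2-enyl)-2-[4-(triisopropylsilyloxy)phenyl]-4H-chromen-4-one | CC(C)=CCc1cc2c(c(CC=C(C)C)c1O)oc(-c1ccc(O[Si](C(C)C)(C(C)C)C(C)C)cc1)cc2=O | intermediate
18 | 7-(tert-butyldimethylsilyloxy)-6,8-bis(3-methylbut-2-enyl)-2-[4-(triisopropylsilyloxy)phenyl]-4H-chromen-4-one | CC(C)=CCc1cc2c(c(CC=C(C)C)c1O[Si](C)(C)C(C)(C)C)oc(-c1ccc(O[Si](C(C)C)(C(C)C)C(C)C)cc1)cc2=O | intermediate
19 | (2S)-7-(tert-butyldimethylsilyloxy)-4-[diethoxy(methyl)silyloxy]-6,8-bis(3-methylbut-2-enyl)-2-[4-(triisopropylsilyloxy)phenyl]-2H-chromene | CC(C)=CCc1cc2c(c(CC=C(C)C)c1O[Si](C)(C)C(C)(C)C)O[C@H](c1ccc(O[Si](C(C)C)(C(C)C)C(C)C)cc1)C=C2O[Si](C)(OCC)OCC | intermediate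
20 | (2S)-7-(tert-butyldimethylsilyloxy)-6,8-bis(3-methylbut-2-enyl)-2-[4-(triisopropylsilyloxy)phenyl]-2,3-dihydro-4H-chromen-4-one | CC(C)=CCc1cc2c(c(CC=C(C)C)c1O[Si](C)(C)C(C)(C)C)O[C@H](c1ccc(O[Si](C(C)C)(C(C)C)C(C)C)cc1)CC2=O | intermediate
21 | (2S)-7-hydroxy-2-(4-hydroxyphenyl)-6,8-bis(3-methylbut-2-enyl)-2,3-dihydro-4H-chromen-4-one (CNP0283993.2) | CC(C)=CCc1cc2c(c(CC=C(C)C)c1O)O[C@H](c1ccc(O)cc1)CC2=O | target

**Step count**

Total: 11 steps. Longest linear sequence: 9 steps (steps 1–5 and 8–11, from resorcinol); steps 6–7 make the alkyne branch.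

**Steps most likely to fail**

1. Step 8. The aroylpalladium intermediate may be consumed by the free phenols or the amine (ester or amide formation), coupling may occur without CO insertion, or the silyl ether may be lost at the temperature required. The fallback forms the same ynone by acylation of an aryllithium instead of by carbonylation. It sets out from aryllithium 8 (generated from 7 as in step 4) and alkyne 13. Alkyne 13 is deprotonated with n-BuLi in THF at −78 °C to {[4-(triisopropylsilyloxy)phenyl]ethynyl}lithium F1. F1 is acylated with N-methoxy-N-methylcarbamoyl chloride to the alkynyl Weinreb amide N-methoxy-N-methyl-3-[4-(triisopropylsilyloxy)phenyl]prop-2-ynamide F2. Addition of 8 to F2 at −78 °C gives 1-[2,4-bis(methoxymethoxy)-3,5-bis(3-methylbut-2-enyl)phenyl]-3-[4-(triisopropylsilyloxy)phenyl]prop-2-yn-1-one F3. Methanolic HCl removes the acetals to give ynone 15, and diethylamine closes it through 16. The fallback comes back to the route at 17.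

2. Step 10. Hydride transfer to the electron-rich vinylogous ester may be sluggish, facial selectivity may be poor, or the C2 configuration may erode through ring opening at the enolate stage. The fallback sets out from 18 and uses a non-selective 1,4-reduction with L-Selectride (THF, −78 °C) to give racemic 7-(tert-butyldimethylsilyloxy)-6,8-bis(3-methylbut-2-enyl)-2-[4-(triisopropylsilyloxy)phenyl]-2,3-dihydro-4H-chromen-4-one F4. Kinetic resolution by Noyori-type asymmetric transfer hydrogenation follows (RuCl(p-cymene)(TsDPEN), HCO2H/Et3N). The catalyst antipode is chosen so that the 2R ketone is reduced faster, to (2R,4R)-7-(tert-butyldimethylsilyloxy)-6,8-bis(3-methylbut-2-enyl)-2-[4-(triisopropylsilyloxy)phenyl]-3,4-dihydro-2H-chromen-4-ol F5. The unreacted 2S ketone is separated by chromatography, and the fallback comes back to the route at 20.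

3. Step 5. The liberated phenols may add across the neighbouring prenyl double bonds under protic acid (chroman ring formation), or the alkenes may be hydrochlorinated, before acetal cleavage is complete. The fallback avoids protic acid. It sets out from 9 and treats it with TMSOTf and 2,2'-bipyridyl in CH2Cl2 at 0 °C, which exchanges both aryl MOM ethers for silyl ethers to give 1-iodo-3,5-bis(3-methylbut-2-enyl)-2,4-bis(trimethylsilyloxy)benzene F6. The labile aryl trimethylsilyl ethers are then hydrolysed with water (or K2CO3/MeOH) at rt, and the fallback comes back to the route at 10.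

**Further compounds**

F1 | step 8 | {[4-(triisopropylsilyloxy)phenyl]ethynyl}lithium | [Li]C#Cc1ccc(O[Si](C(C)C)(C(C)C)C(C)C)cc1
F2 | step 8 | N-methoxy-N-methyl-3-[4-(triisopropylsilyloxy)phenyl]prop-2-ynamide | CON(C)C(=O)C#Cc1ccc(O[Si](C(C)C)(C(C)C)C(C)C)cc1
F3 | step 8 | 1-[2,4-bis(methoxymethoxy)-3,5-bis(3-methylbut-2-enyl)phenyl]-3-[4-(triisopropylsilyloxy)phenyl]prop-2-yn-1-one | COCOc1c(C(=O)C#Cc2ccc(O[Si](C(C)C)(C(C)C)C(C)C)cc2)cc(CC=C(C)C)c(OCOC)c1CC=C(C)C
F4 | step 10 | racemic 7-(tert-butyldimethylsilyloxy)-6,8-bis(3-methylbut-2-enyl)-2-[4-(triisopropylsilyloxy)phenyl]-2,3-dihydro-4H-chromen-4-one | CC(C)=CCc1cc2c(c(CC=C(C)C)c1O[Si](C)(C)C(C)(C)C)OC(c1ccc(O[Si](C(C)C)(C(C)C)C(C)C)cc1)CC2=O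
F5 | step 10 | (2R,4R)-7-(tert-butyldimethylsilyloxy)-6,8-bis(3-methylbut-2-enyl)-2-[4-(triisopropylsilyloxy)phenyl]-3,4-dihydro-2H-chromen-4-ol | CC(C)=CCc1cc2c(c(CC=C(C)C)c1O[Si](C)(C)C(C)(C)C)O[C@@H](c1ccc(O[Si](C(C)C)(C(C)C)C(C)C)cc1)C[C@H]2O
F6 | step 5 | 1-iodo-3,5-bis(3-methylbut-2-enyl)-2,4-bis(trimethylsilyloxy)benzene | C[Si](C)(C)Oc1c(I)cc(CC=C(C)C)c(O[Si](C)(C)C)c1CC=C(C)C
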